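Assumption: tamadone has no stereocentre, stereogenic axis or stereogenic double bond, so it is achiral. There is no enantiomer to select, and the SMILES is taken as the full structure.

**Retrosynthetic overview**
1. The C5–OH bond is made last, by C4-carbonyl-directed C–H oxygenation of the 5-unsubstituted flavone 6.
2. Ring C is the only ring formed. Its O1–C8a bond comes from dehydrogenative coupling of the diketone enol oxygen with one of the two equivalent ortho C–H bonds of a 3,4,5-trimethoxybenzoyl group (4 → 5).
3. The C3–C4 bond comes from a crossed Claisen condensation of ketone 2 (ring B) with ester 3 (ring A).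
4. Rings A and B are bought. Benzyl ethers keep the 2'-OH from closing the wrong pyranone.

**Route**

Step 1
Reactants: 1 2',4'-dihydroxyacetophenone (resacetophenone)
Product: 2 2',4'-bis(benzyloxy)acetophenone
Conditions: BnBr (2.4 equiv), K2CO3 (3 equiv), DMF, 80 °C, 6 h
Reagents that add atoms: benzyl bromide, BrCc1ccccc1
Why: Double Williamson ether synthesis, in which the free 4-OH reacts first and hot K2CO3/DMF also alkylates the hydrogen-bonded 2-OH, so this phenol can never condense onto the later diketone.

Step 2
Reactants: 2 2',4'-bis(benzyloxy)acetophenone; 3 methyl 3,4,5-trimethoxybenzoate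
Product: 4 1-[2,4-bis(benzyloxy)phenyl]-3-(3,4,5-trimethoxyphenyl)propane-1,3-dione (mainly the chelated enol)
Conditions: NaH (2.5 equiv), THF, 65 °C, 5 h; then 1 M HCl, 0 °C
Reagents that add atoms: none
Why: Crossed Claisen condensation, in which only 2 is enolisable, 3 cannot self-condense, deprotonation of the acidic 1,3-diketone by the second equivalent of base makes the acyl transfer irreversible, and benzyl and methyl ethers are inert to NaH.

Step 3
Reactants: 4 1-[2,4-bis(benzyloxy)phenyl]-3-(3,4,5-trimethoxyphenyl)propane-1,3-dione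
Product: 5 2-[2,4-bis(benzyloxy)phenyl]-6,7,8-trimethoxy-4H-chromen-4-one
Conditions: 9-mesityl-3,6-di-tert-butyl-10-phenylacridinium tetrafluoroborate (5 mol%), Co(dmgH)2(py)Cl (8 mol%), 2,6-lutidine (20 mol%), MeCN/HFIP 4:1 (0.02 M), 455 nm LEDs, Ar, 30 °C, 24 h
Reagents that add atoms: none
Why: Proposed new method: acceptorless, H2-evolving coupling of an enol O–H with an aryl C–H that closes the 4-pyranone. The excited acridinium (about +2.1 V vs SCE) oxidises the enolised trimethoxybenzoyl π-system to its radical cation. HFIP and lutidine break the enol chelate, so the C3–C4 rotamer that holds the ring-B-side enol oxygen over ring A becomes populated. That oxygen attacks the ortho carbon of ring A, which is para to one OMe and ortho to another and therefore carries the highest positive charge. Six-membered O-closure is the only closure the geometry allows, because attack through carbon would give a four-membered ring, and closure onto C6'–H of ring B would hit a carbon meta to both OBn groups that carries no charge. The resulting cyclohexadienyl radical, stabilised by two OMe groups, is oxidised and deprotonated in the cobaloxime cycle (trivalent cobalt is reduced by the acridinyl radical to divalent cobalt, which takes up the electron and proton as a cobalt hydride and releases H2). Because the two ortho C–H bonds are equivalent, only one regioisomer can form. The closest known reaction types are the photoredox/cobaloxime dehydrogenative lactonisation of biaryl-2-carboxylic acids and the FeCl3-mediated oxidative C–O ring closure of electron-rich α-aryl ketones to benzofurans; a 1,3-diketone enol acting as a vinylogous acid to close a chromone in this way has not been shown.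

Step 4
Reactants: 5 2-[2,4-bis(benzyloxy)phenyl]-6,7,8-trimethoxy-4H-chromen-4-one
Product: 6 2-(2,4-dihydroxyphenyl)-6,7,8-trimethoxy-4H-chromen-4-one
Conditions: H2 (1 atm), 10% Pd/C, EtOAc/MeOH 1:1, 23 °C, 3 h
Reagents that add atoms: none
Why: Catalytic hydrogenolysis of aryl benzyl ethers, which at 1 atm and room temperature leaves the flavone C2=C3 bond and the methyl ethers untouched, and removing the benzyl groups here avoids their acidolysis and oxidation in step 5.

Step 5
Reactants: 6 2-(2,4-dihydroxyphenyl)-6,7,8-trimethoxy-4H-chromen-4-one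
Product: 9 tamadone (5-hydroxy-2-(2,4-dihydroxyphenyl)-6,7,8-trimethoxy-4H-chromen-4-one), via flavone bis(trifluoroacetate) 7 (not isolated), via flavone tris(trifluoroacetate) 8 (not isolated)
Conditions: [RuCl2(p-cymene)]2 (5 mol%), PhI(OCOCF3)2 (1.5 equiv), TFA/TFAA 3:2, 80 °C, 6 h; evaporate; then MeOH, 40 °C, 1 h
Reagents that add atoms: [bis(trifluoroacetoxy)iodo]benzene, O=C(OI(OC(=O)C(F)(F)F)c1ccccc1)C(F)(F)F (source of the C5 oxygen); trifluoroacetic anhydride, O=C(OC(=O)C(F)(F)F)C(F)(F)F (trifluoroacetyl groups of 7 and 8 only)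
Why: Ketone-directed ruthenium-catalysed C–H oxygenation, known for C5 of flavones and chromones, in which TFAA first masks both ring B phenols as electron-poor trifluoroacetates (7), the C4 carbonyl guides carboxylate-assisted ruthenation by divalent ruthenium to the only peri C–H (C5–H, five-membered ruthenacycle), oxidation by the trivalent-iodine reagent to tetravalent ruthenium and C–O reductive elimination give the over-oxidation-resistant aryl trifluoroacetate 8, and methanolysis frees all three phenols.

**Compound list**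
1 | 2',4'-dihydroxyacetophenone | CC(=O)c1ccc(O)cc1O | starting material
2 | 2',4'-bis(benzyloxy)acetophenone | CC(=O)c1ccc(OCc2ccccc2)cc1OCc1ccccc1 | intermediate
3 | methyl 3,4,5-trimethoxybenzoate | COC(=O)c1cc(OC)c(OC)c(OC)c1 | starting material
4 | 1-[2,4-bis(benzyloxy)phenyl]-3-(3,4,5-trimethoxyphenyl)propane-1,3-dione | O=C(CC(=O)c1cc(OC)c(OC)c(OC)c1)c1ccc(OCc2ccccc2)cc1OCc1ccccc1 | intermediate
5 | 2-[2,4-bis(benzyloxy)phenyl]-6,7,8-trimethoxy-4H-chromen-4-one | COc1cc2c(=O)cc(-c3ccc(OCc4ccccc4)cc3OCc3ccccc3)oc2c(OC)c1OC | intermediate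
6 | 2-(2,4-dihydroxyphenyl)-6,7,8-trimethoxy-4H-chromen-4-one | COc1cc2c(=O)cc(-c3ccc(O)cc3O)oc2c(OC)c1OC | intermediate
7 | 4-(6,7,8-trimethoxy-4-oxo-4H-chromen-2-yl)benzene-1,3-diyl bis(trifluoroacetate) | COc1cc2c(=O)cc(-c3ccc(OC(=O)C(F)(F)F)cc3OC(=O)C(F)(F)F)oc2c(OC)c1OC | intermediate
8 | 2-[2,4-bis(trifluoroacetoxy)phenyl]-6,7,8-trimethoxy-4-oxo-4H-chromen-5-yl trifluoroacetate | COc1c(OC(=O)C(F)(F)F)c2c(=O)cc(-c3ccc(OC(=O)C(F)(F)F)cc3OC(=O)C(F)(F)F)oc2c(OC)c1OC | intermediate
9 | tamadone, 5-hydroxy-2-(2,4-dihydroxyphenyl)-6,7,8-trimethoxy-4H-chromen-4-one (achiral) | COc1c(OC)c(O)c2c(=O)cc(-c3ccc(O)cc3O)oc2c1OC | target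

**Step count**
Total step count: 5. Longest linear sequence: 5 (1 → 2 → 4 → 5 → 6 → 9).

**Steps most likely to fail**

Step 3 (the proposed new step) is the largest risk.
- The chelated enol may simply return the electron without cyclising.
- The hole may sit on ring B and trigger ipso attack at the 2'-benzyloxy carbon, which would give the ring-swapped flavone.
- A benzyl ether may be oxidised.

The fallback uses known chemistry and puts a halogen where the C–H bond was. It sets out from 3. Ring bromination (NBS, MeCN, 23 °C) gives methyl 2-bromo-3,4,5-trimethoxybenzoate F1. Claisen condensation of F1 with 2 (NaH, THF, 65 °C) gives 1-[2,4-bis(benzyloxy)phenyl]-3-(2-bromo-3,4,5-trimethoxyphenyl)propane-1,3-dione F2. Intramolecular Ullmann-type O-arylation (CuI 10 mol%, K2CO3, DMF, 110 °C) then closes the same O1–C8a bond, and the fallback comes back to the route at 5.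

Step 5 is the second risk.
- The C5–H bond is flanked by the 6-OMe group, so ruthenation may be slow.
- The trivalent-iodine oxidant may then attack ring A or C3 instead.

The fallback replaces C–H activation with pre-installed halogen handles. It sets out from 2.
- Commercial 3,4,5-trimethoxybenzoic acid is dibrominated (Br2, AcOH, 50 °C) to 2,6-dibromo-3,4,5-trimethoxybenzoic acid F3.
- This acid is converted ((COCl)2, cat. DMF, CH2Cl2) into 2,6-dibromo-3,4,5-trimethoxybenzoyl chloride F4.
- The lithium enolate of 2 (LiHMDS 2.2 equiv, THF, −78 °C) is acylated with F4 to give 1-[2,4-bis(benzyloxy)phenyl]-3-(2,6-dibromo-3,4,5-trimethoxyphenyl)propane-1,3-dione F5.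
- CuI/K2CO3 in DMF at 110 °C closes ring C on one bromide and gives 2-[2,4-bis(benzyloxy)phenyl]-5-bromo-6,7,8-trimethoxy-4H-chromen-4-one F6.
- Copper-mediated methoxylation (NaOMe, CuBr, DMF/MeOH, 110 °C) gives 2-[2,4-bis(benzyloxy)phenyl]-5,6,7,8-tetramethoxy-4H-chromen-4-one F7.
- BCl3 with pentamethylbenzene (CH2Cl2, −78 to 0 °C) cleaves the carbonyl-chelated 5-OMe and both benzyl ethers.

The fallback comes back to the route at 9.

Step 2 is the third risk. An ortho-substituted, electron-rich ketone enolate meets an electron-rich and therefore poorly electrophilic ester, so conversion may stall or a retro-Claisen reaction may intervene. The fallback swaps acyl substitution for aldol addition followed by oxidation. It sets out from 2. LDA (THF, −78 °C) followed by commercial 3,4,5-trimethoxybenzaldehyde gives racemic 1-[2,4-bis(benzyloxy)phenyl]-3-hydroxy-3-(3,4,5-trimethoxyphenyl)propan-1-one F8. Its stereocentre is erased by Dess–Martin periodinane oxidation (CH2Cl2, 23 °C), and the fallback comes back to the route at 4.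

**Further compounds**
F1 | step 3 | methyl 2-bromo-3,4,5-trimethoxybenzoate | COC(=O)c1cc(OC)c(OC)c(OC)c1Br
F2 | step 3 | 1-[2,4-bis(benzyloxy)phenyl]-3-(2-bromo-3,4,5-trimethoxyphenyl)propane-1,3-dione | O=C(CC(=O)c1cc(OC)c(OC)c(OC)c1Br)c1ccc(OCc2ccccc2)cc1OCc1ccccc1
F3 | step 5 | 2,6-dibromo-3,4,5-trimethoxybenzoic acid | COc1c(Br)c(C(=O)O)c(Br)c(OC)c1OC
F4 | step 5 | 2,6-dibromo-3,4,5-trimethoxybenzoyl chloride | COc1c(Br)c(C(=O)Cl)c(Br)c(OC)c1OC
F5 | step 5 | 1-[2,4-bis(benzyloxy)phenyl]-3-(2,6-dibromo-3,4,5-trimethoxyphenyl)propane-1,3-dione | COc1c(Br)c(C(=O)CC(=O)c2ccc(OCc3ccccc3)cc2OCc2ccccc2)c(Br)c(OC)c1OC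
F6 | step 5 | 2-[2,4-bis(benzyloxy)phenyl]-5-bromo-6,7,8-trimethoxy-4H-chromen-4-one | COc1c(Br)c2c(=O)cc(-c3ccc(OCc4ccccc4)cc3OCc3ccccc3)oc2c(OC)c1OC
F7 | step 5 | 2-[2,4-bis(benzyloxy)phenyl]-5,6,7,8-tetramethoxy-4H-chromen-4-one | COc1c(OC)c2c(=O)cc(-c3ccc(OCc4ccccc4)cc3OCc3ccccc3)oc2c(OC)c1OC
F8 | step 2 | racemic 1-[2,4-bis(benzyloxy)phenyl]-3-hydroxy-3-(3,4,5-trimethoxyphenyl)propan-1-one | O=C(CC(O)c1cc(OC)c(OC)c(OC)c1)c1ccc(OCc2ccccc2)cc1OCc1ccccc1
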